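## Structural features

The target is a 4-aryl-1-tetralone in which ring C (C1 carbonyl, C2, C3, C4, C4a, C8a) is fused to ring D, a benzene carrying hydroxyls at C5 and C8. C4 is bonded to C1′ of a naphthalene whose ring A carries the free C4′ hydroxyl and whose ring B carries the C8′ methoxy group, so the two naphthalene oxygens must be told apart. The only stereocentre is C4, which is (S); it is a methine benzylic to ring D and to ring A, wedged between C5–OH and the peri C8′–OMe, with no neighbouring stereocentre to relay from. Ring D is a 2-acylhydroquinone that oxidises to the quinone in air and base, the naphthol is electron-rich, and the aryl ketone can be over-reduced. The C4–H bond is the weak point for configuration, because strong base, radicals or a cation at C1′ or C4a would erase it. The real difficulty is the crowded C4 methine joined to a para-dioxygenated ring whose oxygens flank both C4 and the C1 carbonyl. The key step uses the fact that ring D can be cut at C4a–C8a, C5–C6 and C7–C8 into two alkynes held together by the C4–C3–C2–C1 chain plus acetylene (C6, C7), with boron standing at C5 and C8 where oxygen is needed later.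

## Logic of the disconnections

**26 ⇒ 25.** The O–CH2Ph bond at C4′ is cut. The naphthol is the most oxidisable site and has to be masked through organolithium, rhodium and cobalt chemistry, and benzyl is orthogonal to the C8′ methyl ether. The forward step must remove benzyl without reducing the ketone or touching C4–H.

**25 ⇒ 23.** The C5–O and C8–O bonds go back to C–B bonds and the C1 ketone goes back to its ethylene ketal. Boron survives alkyne chemistry where oxygen on an sp carbon would not. The ketal is chosen over a protected carbinol because a free C1 carbinol next to the C8 boronate would close a five-membered B–O ring, because a carbinol would need oxidation in the presence of C–B bonds or of a hydroquinone, and because a carbinol adds a second stereocentre and so makes the precursor a pair of epimers. The forward step needs an oxidant for C–B that spares electron-rich arenes, followed by mild acid.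

**23 ⇒ 21 + 22.** C4a–C8a, C5–C6 and C7–C8 are cut. Rings C and D and the whole substitution pattern of ring D disappear, leaving an open chain with one stereocentre and a two-carbon gas. The forward step must favour cross-trimerisation over self-oligomerisation of the diyne and must leave C–B and C4–H alone.

**21 ⇒ 18 + 19.** The two C(sp)–B bonds are cut, so that the moisture-sensitive alkynylboronates are made last from a storable terminal diyne. The forward step must metalate two alkyne C–H bonds without deprotonating C4–H, and it consumes one equivalent of 19 for each alkyne.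

**18 ⇒ 17 ⇒ 16 ⇒ 15.** The two C(sp)–Si bonds, then the two ketal C–O bonds, then the oxidation level at C1 are taken back in turn. The silyl caps are needed earlier: the bulky one for the rhodium step, the small one so that the ynone can be ketalised without conjugate addition. The demand is that fluoride, a Lewis acid and a neutral oxidant each leave C4 alone.

**15 ⇒ 13 + 14.** The C1–C8a bond (carbinol to alkyne) is cut, so the second alkyne arrives as a two-carbon nucleophile. The carbinol configuration is irrelevant because it is oxidised.

**13 ⇒ 10 + 11.** The C1–C2 bond is cut. Conjugate addition to an enal can only deliver the chain C4–C3–C2, so C1 is added as a one-carbon ylide. C4 is β to the reacting carbonyl and cannot enolise.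

**10 ⇒ 8 + 9.** The C4–C4a bond (stereocentre to alkyne) is cut. This is the one bond at C4 whose formation has a catalytic enantioselective version with the aryl group already in place. It removes the stereocentre and leaves a flat enal. The demand is catalyst-controlled facial selectivity and 1,4- over 1,2-addition on a crowded β-naphthyl enal.

**8 ⇒ 5 + 6.** The C3=C4 bond is cut into an aldehyde and a two-carbon ylide. The forward step must give the E-enal and must not homologate twice.

**5 ⇒ 4 ⇒ 3 ⇒ 1.** The O–benzyl bond is cut, the C4′ methyl ether is restored, and the C4–C1′ bond (formyl to ring) is cut. In 3 the formyl group distinguishes the two methoxy groups (one para-conjugated, one peri), which symmetric 1 cannot do. The forward steps need mono-formylation para to a methoxy group and demethylation at the conjugated oxygen only.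

## Other disconnections considered

Alternative 1: The cut is at C1′–C8a′ and C4′–C4a′. Ring A is assembled from the four carbons and the oxygen of a furan plus the two aryne carbons of ring B.

- *Forward key step.* Fluoride releases the methoxy-substituted aryne from silyl triflate A3. It adds across the 2- and 5-positions of the furan in tetralone A2 to give the oxygen-bridged adduct A1. Acid-promoted opening of the bridge would later give the C4′ naphthol.
- *In its favour.* Rings C and D and the stereocentre are finished before the naphthalene exists. The cycloaddition is fast, mild and metal-free. The C4′ oxygen is born free and already different from the C8′ methoxy group. On this point it is better than the chosen plan, which spends steps 2, 3 and 14 on telling the two oxygens apart.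
- *Against it here.* The required orientation joins the aryne carbon next to the methoxy group to the substituted furan carbon, which is the more crowded mode. The polarisation of such an aryne is expected to give only a weak preference with 2-alkylfurans, so the 5′-methoxy regioisomer would have to be expected and separated. Bridge opening puts positive charge at C1′, directly beside C4–H, where a hydride shift or elimination would destroy the stereocentre. Two aryl pivalates must survive fluoride.
- *Comparison.* Structurally both plans build one arene last, but in the chosen plan the positions of the borons fix the pattern and no regiochemical question exists, whereas A1 is inherently a mixture. Mechanistically a concerted (4+2) addition is simpler than a cobalt cycle. In step economy the steps after A1 are about equal to the two after 23, but A2 still needs its own enantioselective synthesis, so no overall saving is evident.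

Alternative 2: The cut is at C8′–C8a′. Ring B is closed last onto a benzene that already carries the benzyloxy group and the tetralone.

- *Forward key step.* Irradiation of the Z-enone diazoketone A5 expels nitrogen and triggers Wolff rearrangement to a dienylketene. 6π electrocyclisation onto the free ortho position of ring A and tautomerisation give naphthol A4.
- *In its favour.* Only one ortho position is open, so the regiochemistry is as certain as in the chosen plan (equal). The C8′ oxygen appears as a free phenol beside a benzyl-protected C4′ oxygen, so O-methylation differentiates the two by construction; this is better than the selective demethylation of step 2. The reaction is unimolecular, so it has no cross- versus self-reaction problem; this is also better than the key step chosen here.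
- *Against it here.* The new bond forms at the carbon flanked by the tetralone-bearing C1′, so peri congestion is built into the bond-forming event. The vinyl diazoketone can close to a pyrazole, the alkene can lose the Z geometry needed for closure, and the ketene can be intercepted by nucleophiles. A5 must be made on a substrate that already contains the whole tetralone, and the disconnection says nothing about how C4 and rings C and D are made. After A4, O-methylation, ketal hydrolysis, ester cleavage and debenzylation remain.
- *Comparison.* Structurally it forms one ring and one bond, against two rings and three bonds in step 12. Mechanistically it is a clean pericyclic cascade against a metal-templated one. In step economy it would be longer, because the most demanding part of the molecule is left to other chemistry.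

Alternative 3: The cut is at C8a–C1 and C1–C2, with C1 supplied by carbon monoxide A8.

- *Forward key step.* The terminal alkene of allyl arene A7 is hydroborated at C2 with a bulky dialkylborane. Palladium-catalysed carbonylative alkyl–aryl coupling at the C8a–Br bond then closes ring C and gives ketone A6.
- *In its favour.* C1 arrives directly at the ketone oxidation level, where the chosen plan needs steps 7 to 9 and part of step 13; on this point the alternative is better. Ring D is bought as a hydroquinone ether and not built. Only one acidic deprotection follows A6, which is equal to or better than the two steps after 23. The route would probably be the shortest of all.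
- *Against it here.* The bromide is flanked by an alkoxy group and the diarylmethine, so oxidative addition to zerovalent palladium and CO insertion are both slowed. Direct coupling without CO would close a five-membered ring and compete. In A7 the C4–H is allylic and doubly benzylic, so base or a palladium hydride can move the alkene into conjugation and erase the stereocentre. Making A7 as one enantiomer means forming a 1,1-diarylallyl centre between two ortho-substituted arenes, which is at least as hard as step 5.
- *Comparison.* Structurally it closes ring C only, with every oxygen in place. Mechanistically it has three competing palladium pathways, against one main competitor in the cobalt cycle. The chosen plan keeps C4 as a propargylic, non-allylic centre until ring closure, which is the safer environment for the configuration. In step economy the alternative is expected to be better.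

Key step: step 12

**Remarks on the chemistry**

- The (S)-enantiomer of DTBM-SEGPHOS is assumed to deliver the alkynyl group to the Si face of C4 in 8, by analogy with simpler β-aryl enals; if the sense proves opposite, the (R)-ligand is used and nothing else changes.
- C1 passes through the key step as an ethylene ketal and not as a silyl-protected carbinol; the skeleton, the bonds formed and the rings closed are unchanged.
- Acetylene is used only at atmospheric pressure as a slow stream through the solution.
- 1,5-Dimethoxynaphthalene is taken as a purchased starting material.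

## Route

Step 1
Reactants: 1 1,5-dimethoxynaphthalene
Product: 3 4,8-dimethoxy-1-naphthaldehyde, via iminium chloride 2 (not isolated)
Conditions: POCl3, DMF, 0 → 80 °C; then aq. NaOH, 0 °C
Reagents that add atoms: N,N-dimethylformamide CN(C)C=O; water O
Why: Vilsmeier–Haack formylation: the chloroiminium electrophile attacks para to a methoxy group (C4, equivalent to C8 by symmetry), and the iminium product is deactivated towards a second attack. Hydrolysis gives the aldehyde, whose carbon becomes C4 of the target and whose bond to the ring is the C4–C1′ bond.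

Step 2
Reactants: 3 4,8-dimethoxy-1-naphthaldehyde
Product: 4 4-hydroxy-8-methoxy-1-naphthaldehyde
Conditions: NaSEt, DMF, 100 °C; then aq. HCl
Reagents that add atoms: none
Why: Nucleophilic (SN2) O-demethylation by thiolate: only the C4 oxygen is para-conjugated with the formyl group and leaves as a stabilised vinylogous carboxylate, while the peri C8 oxygen has no such conjugation. The C4 ether should therefore cleave first, and the naphthoxide formed then deactivates the molecule towards a second cleavage.

Step 3
Reactants: 4 4-hydroxy-8-methoxy-1-naphthaldehyde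
Product: 5 4-(benzyloxy)-8-methoxy-1-naphthaldehyde
Conditions: BnBr, K2CO3, DMF, rt
Reagents that add atoms: benzyl bromide BrCc1ccccc1
Why: Williamson etherification of the acidic para-formyl naphthol. The benzyl ether is inert to organolithiums, rhodium, cobalt and amine N-oxide and is removed last by hydrogenolysis.

Step 4
Reactants: 5 4-(benzyloxy)-8-methoxy-1-naphthaldehyde; 6 (1,3-dioxolan-2-ylmethyl)triphenylphosphonium bromide
Product: 8 (E)-3-[4-(benzyloxy)-8-methoxynaphthalen-1-yl]prop-2-enal, via alkenyl dioxolane 7 (not isolated)
Conditions: KOtBu, THF, 0 °C → rt; then 1 M HCl, rt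
Reagents that add atoms: water O
Why: Wittig olefination with an acetal-masked two-carbon ylide, then acetal hydrolysis in the same flask. The masked aldehyde cannot be homologated a second time, and acid equilibrates the alkene to the conjugated E-enal.

Step 5
Reactants: 8 (E)-3-[4-(benzyloxy)-8-methoxynaphthalen-1-yl]prop-2-enal; 9 (triisopropylsilyl)acetylene
Product: 10 (S)-3-[4-(benzyloxy)-8-methoxynaphthalen-1-yl]-5-(triisopropylsilyl)pent-4-ynal
Conditions: [Rh(OAc)(C2H4)2]2 (2.5 mol%), (S)-DTBM-SEGPHOS (6 mol%), MeOH, 40 °C
Reagents that add atoms: none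
Why: Rhodium-catalysed asymmetric conjugate alkynylation of a β-aryl enal: acetate-assisted metalation of 9 gives an alkynyl complex of monovalent rhodium, which inserts the enal C=C bond and is protonated by methanol. The bulky silyl group and ligand suppress alkyne dimerisation and 1,2-addition, and the C2-symmetric bisphosphine selects the Si face of C4, so (S)-C4 is set under catalyst control.

Step 6
Reactants: 10 (S)-3-[4-(benzyloxy)-8-methoxynaphthalen-1-yl]-5-(triisopropylsilyl)pent-4-ynal; 11 (methoxymethyl)triphenylphosphonium chloride
Product: 13 (S)-4-[4-(benzyloxy)-8-methoxynaphthalen-1-yl]-6-(triisopropylsilyl)hex-5-ynal, via methyl enol ether 12 (not isolated)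
Conditions: KOtBu, THF, 0 °C → rt; then 2 M HCl, rt
Reagents that add atoms: water O
Why: Wittig methoxymethylenation followed by enol ether hydrolysis (one-carbon homologation) adds C1. C4 is β to the reacting carbonyl and γ to the new one, so neither the ylide nor aqueous acid can epimerise it.

Step 7
Reactants: 13 (S)-4-[4-(benzyloxy)-8-methoxynaphthalen-1-yl]-6-(triisopropylsilyl)hex-5-ynal; 14 (trimethylsilyl)acetylene
Product: 15 (6S)-6-[4-(benzyloxy)-8-methoxynaphthalen-1-yl]-8-(triisopropylsilyl)-1-(trimethylsilyl)octa-1,7-diyn-3-ol (both C3 epimers)
Conditions: n-BuLi, THF, −78 °C; then 13, −78 → 0 °C; H2O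
Reagents that add atoms: none
Why: 1,2-Addition of a lithium acetylide to an aldehyde brings in the second alkyne (future C8a and C8). The new carbinol centre is left uncontrolled because step 8 removes it.

Step 8
Reactants: 15 (6S)-6-[4-(benzyloxy)-8-methoxynaphthalen-1-yl]-8-(triisopropylsilyl)-1-(trimethylsilyl)octa-1,7-diyn-3-ol
Product: 16 (6S)-6-[4-(benzyloxy)-8-methoxynaphthalen-1-yl]-8-(triisopropylsilyl)-1-(trimethylsilyl)octa-1,7-diyn-3-one
Conditions: Dess–Martin periodinane, CH2Cl2, 0 °C → rt
Reagents that add atoms: none
Why: Dess–Martin oxidation of a propargylic alcohol to the ynone under neutral conditions. C4 is γ to the new carbonyl and is not activated by it.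

Step 9
Reactants: 16 (6S)-6-[4-(benzyloxy)-8-methoxynaphthalen-1-yl]-8-(triisopropylsilyl)-1-(trimethylsilyl)octa-1,7-diyn-3-one
Product: 17 {(3S)-3-[4-(benzyloxy)-8-methoxynaphthalen-1-yl]-5-{2-[(trimethylsilyl)ethynyl]-1,3-dioxolan-2-yl}pent-1-yn-1-yl}triisopropylsilane
Conditions: (TMSOCH2)2, TMSOTf (10 mol%), CH2Cl2, −78 → −20 °C; pyridine quench
Reagents that add atoms: 1,2-bis(trimethylsilyloxy)ethane C[Si](C)(C)OCCO[Si](C)(C)C
Why: TMSOTf-catalysed ketalisation with the bis(silyl) ether of ethylene glycol, a method that works on conjugated ynones at low temperature; the silyl cap on the alkyne blocks conjugate addition of the glycol. The ketal stores C1 at the ketone oxidation level and removes the extra stereocentre a protected carbinol would carry.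

Step 10
Reactants: 17 {(3S)-3-[4-(benzyloxy)-8-methoxynaphthalen-1-yl]-5-{2-[(trimethylsilyl)ethynyl]-1,3-dioxolan-2-yl}pent-1-yn-1-yl}triisopropylsilane
Product: 18 2-{(3R)-3-[4-(benzyloxy)-8-methoxynaphthalen-1-yl]pent-4-yn-1-yl}-2-ethynyl-1,3-dioxolane
Conditions: Bu4NF, THF, 0 °C → rt; H2O
Reagents that add atoms: none
Why: Fluoride-induced protodesilylation of both alkynyl silanes (C(sp)–Si cleavage). Ketal and ethers are inert, and hydrated fluoride at 0 °C is not basic enough to remove the benzylic propargylic C4–H; the descriptor changes from S to R only because the silicon is lost from the alkyne.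

Step 11
Reactants: 18 2-{(3R)-3-[4-(benzyloxy)-8-methoxynaphthalen-1-yl]pent-4-yn-1-yl}-2-ethynyl-1,3-dioxolane; 19 2-isopropoxy-4,4,5,5-tetramethyl-1,3,2-dioxaborolane (2.2 equiv, one boronate for each alkyne)
Product: 21 (3R)-3-[4-(benzyloxy)-8-methoxynaphthalen-1-yl]-6,6-(ethylenedioxy)octa-1,7-diyne-1,8-diyl bis(pinacolboronate), via dilithium bis(borate) 20 (not isolated)
Conditions: n-BuLi (2.05 equiv), THF, −78 °C; 19 (2.2 equiv), −78 °C; HCl in Et2O, −78 °C → rt; filtration under Ar
Reagents that add atoms: 2-isopropoxy-4,4,5,5-tetramethyl-1,3,2-dioxaborolane CC(C)OB1OC(C)(C)C(C)(C)O1 (the second equivalent of 19, which supplies the second boronate)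
Why: Borylation of lithium acetylides: the two terminal alkyne C–H bonds are far more acidic than C4–H, each acetylide adds to one molecule of the isopropoxyboronate to give a bis(ate) complex, and anhydrous acid expels isopropanol from each boron. The product is filtered and used at once because alkynyl C–B bonds hydrolyse easily.

Step 12
Reactants: 21 (3R)-3-[4-(benzyloxy)-8-methoxynaphthalen-1-yl]-6,6-(ethylenedioxy)octa-1,7-diyne-1,8-diyl bis(pinacolboronate); 22 acetylene
Product: 23 (4′S)-4′-[4-(benzyloxy)-8-methoxynaphthalen-1-yl]-5′,8′-bis(4,4,5,5-tetramethyl-1,3,2-dioxaborolan-2-yl)-3′,4′-dihydro-2′H-spiro[1,3-dioxolane-2,1′-naphthalene]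
Conditions: CpCo(CO)2 (20 mol%), acetylene (1 atm, slow stream), toluene, hν (visible lamp), 110 °C, slow addition of 21
Reagents that add atoms: none
Why: Loss of CO from CpCo(CO)2 under light and heat gives a monovalent CpCo fragment that binds both alkynes of 21 and couples them oxidatively to a trivalent cobaltacyclopentadiene; acetylene then coordinates and inserts, and reductive elimination releases the arene and returns monovalent cobalt. The closest known reaction type is the CpCo-catalysed (2+2+2) co-cyclisation of α,ω-diynes with monoalkynes, which tolerates alkynylboronic esters. Ring C closes in the oxidative coupling, where the four-atom tether C4–C3–C2–C1 forces the two internal alkyne carbons together, so C4a–C8a forms intramolecularly as the fusion bond of a six-membered carbocycle. Ring D closes in the second stage, when the two boron-bearing carbons next to cobalt bond to the two carbons of acetylene (C5–C6 and C7–C8) in an intermolecular annulation. No stereocentre is formed; C4 is a spectator propargylic carbon whose configuration from step 5 is carried through, because the medium is neutral and the C4–H bond takes no part. The selectivity needed is cross- over self-trimerisation: the tether makes coupling of the two alkynes on one cobalt faster than any bimolecular pairing, the boryl groups and the quaternary ketal make a second molecule of 21 a poor third partner, and slow addition under excess acetylene keeps the diyne dilute. Regiochemistry cannot arise because acetylene is symmetric, and the untouched C–B bonds fix the later oxygens at C5 and C8.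

Step 13
Reactants: 23 (4′S)-4′-[4-(benzyloxy)-8-methoxynaphthalen-1-yl]-5′,8′-bis(4,4,5,5-tetramethyl-1,3,2-dioxaborolan-2-yl)-3′,4′-dihydro-2′H-spiro[1,3-dioxolane-2,1′-naphthalene]
Product: 25 (S)-4-[4-(benzyloxy)-8-methoxynaphthalen-1-yl]-5,8-dihydroxy-3,4-dihydronaphthalen-1(2H)-one, via bis(aryl borate) 24 (not isolated)
Conditions: Me3NO (anhydrous, 4 equiv), THF, 60 °C; then 2 M HCl, rt, under Ar
Reagents that add atoms: trimethylamine N-oxide C[N+](C)(C)[O-] (two equivalents are consumed, one for each C–B bond); water O
Why: Oxidation of aryl C–B bonds by an amine N-oxide (1,2-shift of aryl from boron to oxygen in the B–O–N adduct) under neutral conditions, then acid hydrolysis of the borate esters and the ketal in the same flask. The phenols stay masked as borates until the air-free acidic work-up, and because C1 is still a ketal during the oxidation there is no Baeyer–Villiger or Dakin-type pathway.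

Step 14
Reactants: 25 (S)-4-[4-(benzyloxy)-8-methoxynaphthalen-1-yl]-5,8-dihydroxy-3,4-dihydronaphthalen-1(2H)-one
Product: 26 (S)-5,8-dihydroxy-4-(4-hydroxy-8-methoxynaphthalen-1-yl)-3,4-dihydronaphthalen-1(2H)-one
Conditions: H2 (1 atm), Pd/C (10%), EtOAc/MeOH, rt
Reagents that add atoms: none
Why: Catalytic hydrogenolysis of an aryl benzyl ether. The hydrogen-bonded ortho-hydroxy aryl ketone and the C–aryl bonds at C4 are slow to reduce at 1 atm and room temperature, and C4 is not touched.

## Compound list

1 | 1,5-dimethoxynaphthalene | COc1cccc2c(OC)cccc12 | starting material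
2 | [(4,8-dimethoxynaphthalen-1-yl)methylidene]dimethyliminium chloride | COc1cccc2c(OC)ccc(C=[N+](C)C)c12.[Cl-] | intermediate
3 | 4,8-dimethoxy-1-naphthaldehyde | COc1cccc2c(OC)ccc(C=O)c12 | intermediate
4 | 4-hydroxy-8-methoxy-1-naphthaldehyde | COc1cccc2c(O)ccc(C=O)c12 | intermediate
5 | 4-(benzyloxy)-8-methoxy-1-naphthaldehyde | COc1cccc2c(OCc3ccccc3)ccc(C=O)c12 | intermediate
6 | (1,3-dioxolan-2-ylmethyl)triphenylphosphonium bromide | [Br-].C1COC(C[P+](c2ccccc2)(c2ccccc2)c2ccccc2)O1 | starting material
7 | 2-{2-[4-(benzyloxy)-8-methoxynaphthalen-1-yl]ethenyl}-1,3-dioxolane (E/Z mixture) | COc1cccc2c(OCc3ccccc3)ccc(C=CC3OCCO3)c12 | intermediate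
8 | (E)-3-[4-(benzyloxy)-8-methoxynaphthalen-1-yl]prop-2-enal | COc1cccc2c(OCc3ccccc3)ccc(/C=C/C=O)c12 | intermediate
9 | (triisopropylsilyl)acetylene | C#C[Si](C(C)C)(C(C)C)C(C)C | starting material
10 | (S)-3-[4-(benzyloxy)-8-methoxynaphthalen-1-yl]-5-(triisopropylsilyl)pent-4-ynal | COc1cccc2c(OCc3ccccc3)ccc(c12)[C@@H](C#C[Si](C(C)C)(C(C)C)C(C)C)CC=O | intermediate
11 | (methoxymethyl)triphenylphosphonium chloride | [Cl-].COC[P+](c1ccccc1)(c1ccccc1)c1ccccc1 | starting material
12 | {(3S)-3-[4-(benzyloxy)-8-methoxynaphthalen-1-yl]-6-methoxyhex-5-en-1-yn-1-yl}triisopropylsilane (E/Z mixture) | COc1cccc2c(OCc3ccccc3)ccc(c12)[C@@H](C#C[Si](C(C)C)(C(C)C)C(C)C)CC=COC | intermediate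
13 | (S)-4-[4-(benzyloxy)-8-methoxynaphthalen-1-yl]-6-(triisopropylsilyl)hex-5-ynal | COc1cccc2c(OCc3ccccc3)ccc(c12)[C@@H](C#C[Si](C(C)C)(C(C)C)C(C)C)CCC=O | intermediate
14 | (trimethylsilyl)acetylene | C#C[Si](C)(C)C | starting material
15 | (6S)-6-[4-(benzyloxy)-8-methoxynaphthalen-1-yl]-8-(triisopropylsilyl)-1-(trimethylsilyl)octa-1,7-diyn-3-ol (C3 epimers) | COc1cccc2c(OCc3ccccc3)ccc(c12)[C@@H](C#C[Si](C(C)C)(C(C)C)C(C)C)CCC(O)C#C[Si](C)(C)C | intermediate
16 | (6S)-6-[4-(benzyloxy)-8-methoxynaphthalen-1-yl]-8-(triisopropylsilyl)-1-(trimethylsilyl)octa-1,7-diyn-3-one | COc1cccc2c(OCc3ccccc3)ccc(c12)[C@@H](C#C[Si](C(C)C)(C(C)C)C(C)C)CCC(=O)C#C[Si](C)(C)C | intermediate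
17 | {(3S)-3-[4-(benzyloxy)-8-methoxynaphthalen-1-yl]-5-{2-[(trimethylsilyl)ethynyl]-1,3-dioxolan-2-yl}pent-1-yn-1-yl}triisopropylsilane | COc1cccc2c(OCc3ccccc3)ccc(c12)[C@@H](C#C[Si](C(C)C)(C(C)C)C(C)C)CCC1(OCCO1)C#C[Si](C)(C)C | intermediate
18 | 2-{(3R)-3-[4-(benzyloxy)-8-methoxynaphthalen-1-yl]pent-4-yn-1-yl}-2-ethynyl-1,3-dioxolane | COc1cccc2c(OCc3ccccc3)ccc(c12)[C@@H](C#C)CCC1(OCCO1)C#C | intermediate
19 | 2-isopropoxy-4,4,5,5-tetramethyl-1,3,2-dioxaborolane | CC(C)OB1OC(C)(C)C(C)(C)O1 | starting material
20 | dilithium bis(isopropoxy)borate complex of 21 | COc1cccc2c(OCc3ccccc3)ccc(c12)[C@@H](C#C[B-]1(OC(C)C)OC(C)(C)C(C)(C)O1)CCC1(OCCO1)C#C[B-]1(OC(C)C)OC(C)(C)C(C)(C)O1.[Li+].[Li+] | intermediate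
21 | (3R)-3-[4-(benzyloxy)-8-methoxynaphthalen-1-yl]-6,6-(ethylenedioxy)octa-1,7-diyne-1,8-diyl bis(pinacolboronate) | COc1cccc2c(OCc3ccccc3)ccc(c12)[C@@H](C#CB1OC(C)(C)C(C)(C)O1)CCC1(OCCO1)C#CB1OC(C)(C)C(C)(C)O1 | intermediate
22 | acetylene | C#C | starting material
23 | (4′S)-4′-[4-(benzyloxy)-8-methoxynaphthalen-1-yl]-5′,8′-bis(4,4,5,5-tetramethyl-1,3,2-dioxaborolan-2-yl)-3′,4′-dihydro-2′H-spiro[1,3-dioxolane-2,1′-naphthalene] | COc1cccc2c(OCc3ccccc3)ccc(c12)[C@@H]1CCC2(OCCO2)c2c(B3OC(C)(C)C(C)(C)O3)ccc(B3OC(C)(C)C(C)(C)O3)c12 | intermediate
24 | (4′S)-4′-[4-(benzyloxy)-8-methoxynaphthalen-1-yl]-5′,8′-bis[(4,4,5,5-tetramethyl-1,3,2-dioxaborolan-2-yl)oxy]-3′,4′-dihydro-2′H-spiro[1,3-dioxolane-2,1′-naphthalene] | COc1cccc2c(OCc3ccccc3)ccc(c12)[C@@H]1CCC2(OCCO2)c2c(OB3OC(C)(C)C(C)(C)O3)ccc(OB3OC(C)(C)C(C)(C)O3)c12 | intermediate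
25 | (S)-4-[4-(benzyloxy)-8-methoxynaphthalen-1-yl]-5,8-dihydroxy-3,4-dihydronaphthalen-1(2H)-one | COc1cccc2c(OCc3ccccc3)ccc(c12)[C@@H]1CCC(=O)c2c(O)ccc(O)c12 | intermediate
26 | (S)-5,8-dihydroxy-4-(4-hydroxy-8-methoxynaphthalen-1-yl)-3,4-dihydronaphthalen-1(2H)-one | COc1cccc2c(O)ccc([C@@H]3CCC(=O)c4c(O)ccc(O)c43)c12 | target

## Step count and least certain steps

Total steps: 14. Longest linear sequence: 14 steps (1 to 26). Eleven steps lead to the precursor 21 and two follow the cycloadduct 23.

**Step 12 (key step).** The most likely failure is self-oligomerisation of 21, or capture of cobalt as an inert η4-cyclobutadiene complex, because little acetylene is dissolved at the temperature needed to free the cobalt. Loss of the alkynyl C–B bonds by protodeborylation before cyclisation is the second risk. The fallback uses iodine as the placeholder for oxygen and a ruthenium catalyst at room temperature. From 18, double lithiation (n-BuLi, THF, −78 °C) and I2 would give the bis(iodoalkyne) F1. Cp*RuCl(cod)-catalysed (2+2+2) cycloaddition with acetylene (1 atm, 1,2-dichloroethane, rt), a known reaction of iodo-terminated diynes, would give the 5′,8′-diiodide F2. Miyaura borylation (B2pin2, PdCl2(dppf), KOAc, dioxane, 90 °C) then rejoins the route at 23.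

**Step 5.** The most likely failure is slow insertion of the crowded, electron-rich β-naphthyl enal into the alkynyl–rhodium bond. That would mean low conversion, alkyne dimerisation, or poor facial selectivity, because the peri methoxy group twists the aryl ring away from the plane the ligand reads. The fallback uses a more electrophilic acceptor and a stoichiometric chiral auxiliary for separation. From 5, Knoevenagel condensation with Meldrum's acid would give the arylidene compound F3. The bromomagnesium acetylide of 9 (from EtMgBr) adds to it in conjugate fashion without a catalyst to give the racemic adduct F4. Heating in wet DMF gives the racemic acid F5 by loss of acetone and CO2. Acylation of (S)-4-benzyloxazolidin-2-one (pivaloyl mixed anhydride, Et3N, LiCl) gives two diastereomeric imides, from which the (3S)-imide F6 is separated by chromatography or crystallisation. LiBH4 gives the alcohol F7, and Dess–Martin oxidation rejoins the route at 10. Half of the material is lost by design.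

**Step 11.** The most likely failure is deprotonation at the benzylic propargylic C4–H by excess base, leading to alkyne–allene isomerisation and racemisation, or hydrolytic loss of the alkynyl C–B bonds during isolation. The fallback is a base-free borylation to a robust boron mask. From 18, Zn(OTf)2/pyridine-catalysed dehydrogenative borylation with 1,8-naphthalenediaminatoborane would give the chromatography-stable bis(alkynylboramide) F8. The same cobalt co-cyclisation with acetylene would give the arene F9. Aqueous HCl in THF removes both diaminonaphthalene groups and the ketal to give the keto bis(boronic acid) F10, and Me3NO oxidation rejoins the route at 25.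

**Step 2.** The most likely failure is attack of thiolate at the wrong methyl group or at the formyl carbon, or cleavage of both ethers on long heating, so that the two oxygens are not cleanly differentiated. The fallback differentiates first and then lets the free hydroxyl direct the C–C bond. From 1, mono-demethylation with one equivalent of NaSEt (the first naphthoxide deactivates the second ether) would give 5-methoxynaphthalen-1-ol F11. NBS in MeCN brominates para to the free hydroxyl to give 4-bromo-5-methoxynaphthalen-1-ol F12. Benzylation (BnBr, K2CO3) gives 1-(benzyloxy)-4-bromo-5-methoxynaphthalene F13. Bromine–lithium exchange (n-BuLi, −78 °C) and DMF rejoin the route at 5.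

**Step 14.** The most likely failure is over-reduction, either hydrogenolysis of the aryl ketone or partial saturation of the electron-rich naphthalene, competing with O-debenzylation. Air oxidation of the hydroquinone during catalyst filtration is a further risk. The fallback replaces hydrogenation by Lewis-acid dealkylation. From 25, BCl3 with pentamethylbenzene as benzyl-cation scavenger (CH2Cl2, −78 °C) cleaves the benzyl ether and leaves the unchelated C8′ methyl ether, giving 26 directly; no new compound is made (F0).

## Further compounds

F1 | step 12 | 2-{(3S)-3-[4-(benzyloxy)-8-methoxynaphthalen-1-yl]-5-iodopent-4-yn-1-yl}-2-(iodoethynyl)-1,3-dioxolane | COc1cccc2c(OCc3ccccc3)ccc(c12)[C@@H](C#CI)CCC1(OCCO1)C#CI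
F2 | step 12 | (4′S)-4′-[4-(benzyloxy)-8-methoxynaphthalen-1-yl]-5′,8′-diiodo-3′,4′-dihydro-2′H-spiro[1,3-dioxolane-2,1′-naphthalene] | COc1cccc2c(OCc3ccccc3)ccc(c12)[C@@H]1CCC2(OCCO2)c2c(I)ccc(I)c12
F3 | step 5 | 5-{[4-(benzyloxy)-8-methoxynaphthalen-1-yl]methylidene}-2,2-dimethyl-1,3-dioxane-4,6-dione | COc1cccc2c(OCc3ccccc3)ccc(C=C3C(=O)OC(C)(C)OC3=O)c12
F4 | step 5 | racemic 5-{1-[4-(benzyloxy)-8-methoxynaphthalen-1-yl]-3-(triisopropylsilyl)prop-2-yn-1-yl}-2,2-dimethyl-1,3-dioxane-4,6-dione | COc1cccc2c(OCc3ccccc3)ccc(c12)C(C#C[Si](C(C)C)(C(C)C)C(C)C)C1C(=O)OC(C)(C)OC1=O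
F5 | step 5 | racemic 3-[4-(benzyloxy)-8-methoxynaphthalen-1-yl]-5-(triisopropylsilyl)pent-4-ynoic acid | COc1cccc2c(OCc3ccccc3)ccc(c12)C(C#C[Si](C(C)C)(C(C)C)C(C)C)CC(O)=O
F6 | step 5 | (S)-4-benzyl-3-{(3S)-3-[4-(benzyloxy)-8-methoxynaphthalen-1-yl]-5-(triisopropylsilyl)pent-4-ynoyl}oxazolidin-2-one | COc1cccc2c(OCc3ccccc3)ccc(c12)[C@@H](C#C[Si](C(C)C)(C(C)C)C(C)C)CC(=O)N1[C@@H](Cc2ccccc2)COC1=O
F7 | step 5 | (S)-3-[4-(benzyloxy)-8-methoxynaphthalen-1-yl]-5-(triisopropylsilyl)pent-4-yn-1-ol | COc1cccc2c(OCc3ccccc3)ccc(c12)[C@@H](C#C[Si](C(C)C)(C(C)C)C(C)C)CCO
F8 | step 11 | 2-{(3R)-3-[4-(benzyloxy)-8-methoxynaphthalen-1-yl]-5-{2-[(2,3-dihydro-1H-naphtho[1,8-de][1,3,2]diazaborinin-2-yl)ethynyl]-1,3-dioxolan-2-yl}pent-1-yn-1-yl}-2,3-dihydro-1H-naphtho[1,8-de][1,3,2]diazaborinine | COc1cccc2c(OCc3ccccc3)ccc(c12)[C@@H](C#CB1Nc2cccc3cccc(N1)c23)CCC1(OCCO1)C#CB1Nc2cccc3cccc(N1)c23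
F9 | step 11 | (4′S)-4′-[4-(benzyloxy)-8-methoxynaphthalen-1-yl]-5′,8′-bis(2,3-dihydro-1H-naphtho[1,8-de][1,3,2]diazaborinin-2-yl)-3′,4′-dihydro-2′H-spiro[1,3-dioxolane-2,1′-naphthalene] | COc1cccc2c(OCc3ccccc3)ccc(c12)[C@@H]1CCC2(OCCO2)c2c(B3Nc4cccc5cccc(N3)c45)ccc(B3Nc4cccc5cccc(N3)c45)c12
F10 | step 11 | {(S)-4-[4-(benzyloxy)-8-methoxynaphthalen-1-yl]-1-oxo-1,2,3,4-tetrahydronaphthalene-5,8-diyl}diboronic acid | COc1cccc2c(OCc3ccccc3)ccc(c12)[C@@H]1CCC(=O)c2c(B(O)O)ccc(B(O)O)c12
F11 | step 2 | 5-methoxynaphthalen-1-ol | COc1cccc2c(O)cccc12
F12 | step 2 | 4-bromo-5-methoxynaphthalen-1-ol | COc1cccc2c(O)ccc(Br)c12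
F13 | step 2 | 1-(benzyloxy)-4-bromo-5-methoxynaphthalene | COc1cccc2c(OCc3ccccc3)ccc(Br)c12
F0 | step 14 | none | none
A1 | alternative 1 | 4-(8-methoxy-1,4-dihydro-1,4-epoxynaphthalen-1-yl)-1-oxo-1,2,3,4-tetrahydronaphthalene-5,8-diyl bis(2,2-dimethylpropanoate) (bridgehead epimers) | COc1cccc2C3OC(C=C3)(c12)[C@@H]1CCC(=O)c2c(OC(=O)C(C)(C)C)ccc(OC(=O)C(C)(C)C)c12
A2 | alternative 1 | (R)-4-(furan-2-yl)-1-oxo-1,2,3,4-tetrahydronaphthalene-5,8-diyl bis(2,2-dimethylpropanoate) | o1cccc1[C@@H]1CCC(=O)c2c(OC(=O)C(C)(C)C)ccc(OC(=O)C(C)(C)C)c12
A3 | alternative 1 | 3-methoxy-2-(trimethylsilyl)phenyl trifluoromethanesulfonate | COc1cccc(OS(=O)(=O)C(F)(F)F)c1[Si](C)(C)C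
A4 | alternative 2 | 4-[4-(benzyloxy)-8-hydroxynaphthalen-1-yl]-3,4-dihydro-2H-spiro[naphthalene-1,2′-[1,3]dioxolane]-5,8-diyl bis(2,2-dimethylpropanoate) | Oc1cccc2c(OCc3ccccc3)ccc(c12)[C@@H]1CCC2(OCCO2)c2c(OC(=O)C(C)(C)C)ccc(OC(=O)C(C)(C)C)c12
A5 | alternative 2 | 4-{4-(benzyloxy)-3-[(Z)-4-diazo-3-oxobut-1-en-1-yl]phenyl}-3,4-dihydro-2H-spiro[naphthalene-1,2′-[1,3]dioxolane]-5,8-diyl bis(2,2-dimethylpropanoate) | [N-]=[N+]=CC(=O)/C=C\c1cc(ccc1OCc1ccccc1)[C@@H]1CCC2(OCCO2)c2c(OC(=O)C(C)(C)C)ccc(OC(=O)C(C)(C)C)c12
A6 | alternative 3 | (S)-4-[8-methoxy-4-(methoxymethoxy)naphthalen-1-yl]-5,8-bis(methoxymethoxy)-3,4-dihydronaphthalen-1(2H)-one | COc1cccc2c(OCOC)ccc(c12)[C@@H]1CCC(=O)c2c(OCOC)ccc(OCOC)c12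
A7 | alternative 3 | (S)-2-bromo-3-{1-[8-methoxy-4-(methoxymethoxy)naphthalen-1-yl]prop-2-en-1-yl}-1,4-bis(methoxymethoxy)benzene | COc1cccc2c(OCOC)ccc(c12)[C@@H](c1c(Br)c(OCOC)ccc1OCOC)C=C
A8 | alternative 3 | carbon monoxide | [C-]#[O+]
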